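**Retrosynthetic overview**
1. Target 15 ⇐ cross-metathesis (allyl → prenyl) of 13; the allyl group is a latent prenyl that survives both epoxidations.
2. 13 ⇐ Shi epoxidation of the one remaining prenyl group of bicyclic 11 (oxirane formed last).
3. 11 ⇐ key C–O bond: enol-directed asymmetric epoxidation of the C6 prenyl group of 8, then 5-exo opening by the same enol oxygen (dihydrofuran ring formed here).
4. 8 ⇐ Pd-catalysed asymmetric dearomative allylation of symmetric deoxycohumulone 6 (sets the quaternary centre).
5. 6 ⇐ double C-prenylation of 3 ⇐ Friedel–Crafts acylation of phloroglucinol (the six-membered ring is bought as the arene).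

Assumption: the sense of induction of the chiral catalysts in steps 3 and 4 cannot be predicted for this substrate class; the ligand enantiomers are to be fixed in a first screen. Tautomers are drawn in one form. Locants C1–C6 for 8 and 10 follow the cyclohexadienone name (C1 ring carbonyl, C2 acyl-bearing, C6 quaternary). BHA = N,N′-(trans-cyclohexane-1,2-diyl)bis(N-hydroxy-2,2-diphenylacetamide).

**Step 1**
Reactants: 1 phloroglucinol; 2 isobutyryl chloride
Product: 3 phlorisobutyrophenone (2-methyl-1-(2,4,6-trihydroxyphenyl)propan-1-one)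
Conditions: AlCl3 (3 equiv), PhNO2–CH2Cl2, rt to 50 °C; aq HCl work-up
Reagents that add atoms: isobutyryl chloride (2), CC(C)C(Cl)=O
Why: Friedel–Crafts C-acylation of the very electron-rich arene, in which the first acyl group deactivates the ring so mono-acylation is clean; no stereocentre is formed.

**Step 2**
Reactants: 3 phlorisobutyrophenone; 4 prenyl bromide
Product: 6 deoxycohumulone (2-methyl-1-[2,4,6-trihydroxy-3,5-bis(3-methylbut-2-en-1-yl)phenyl]propan-1-one), via monoprenyl phlorisobutyrophenone 5 (not isolated)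
Conditions: prenyl bromide (2.0 equiv), 10 % aq KOH, 0 °C, Ar
Reagents that add atoms: prenyl bromide (4), CC(C)=CCBr
Why: base-mediated C-alkylation of the phenoxide in water (hydrogen-bonded oxygen, soft allylic bromide) prenylates the two free ring carbons in turn through 5, and limiting the bromide to two equivalents holds back the dearomatised triprenyl by-product; no stereocentre is formed.

**Step 3**
Reactants: 6 deoxycohumulone; 7 allyl methyl carbonate
Product: 8 (6S)-3,5-dihydroxy-4,6-bis(3-methylbut-2-en-1-yl)-2-(2-methylpropanoyl)-6-(prop-2-en-1-yl)cyclohexa-2,4-dien-1-one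
Conditions: Pd2(dba)3·CHCl3 (2.5 mol %), DACH-phenyl Trost ligand (7.5 mol %, the enantiomer that gives (6S)-8), allyl methyl carbonate (1.05 equiv), degassed CH2Cl2, 0 °C, Ar; used without storage
Reagents that add atoms: allyl methyl carbonate (7), C=CCOC(=O)OC
Why: Tsuji–Trost asymmetric allylic alkylation run as an allylic dearomatisation, in which the phenoxide of symmetric 6 attacks the π-allyl complex formed from zerovalent palladium at one of its two equivalent prenyl-bearing carbons and the chiral diphosphine pocket selects the enantiotopic face, setting the quaternary C6 as (S) in a triketone that cannot re-aromatise.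

**Step 4**
Reactants: 8 (6S)-allyl diprenyl dienone; 9 cumene hydroperoxide
Product: 11 (2S,3aR)-4-hydroxy-2-(2-hydroxypropan-2-yl)-7-(3-methylbut-2-en-1-yl)-5-(2-methylpropanoyl)-3a-(prop-2-en-1-yl)-3,3a-dihydro-1-benzofuran-6(2H)-one, via C6 epoxyprenyl enol 10 (not isolated)
Conditions: Hf(OtBu)4 (20 mol %), BHA ligand (22 mol %, the enantiomer that leads to (R)-epoxide 10), cumene hydroperoxide (1.1 equiv), DMPU (1 equiv), 4 Å MS, toluene, 0 °C to rt
Reagents that add atoms: cumene hydroperoxide (9), CC(C)(OO)c1ccccc1
Why: Proposed new method: the free C5 enol hydroxyl of 8 (a vinylogous acid and the only hydroxyl outside the acyl chelate) binds the tetravalent hafnium bis-hydroxamate alkylperoxide and delivers oxygen to a bishomoallylic alkene; the in-plane C4 methylene pushes the bulky ligand sphere to the C6 side, where the trisubstituted prenyl group reacts in preference to the geminal allyl group on the face chosen by the ligand to give (R)-epoxide 10, which the same metal-bound enol oxygen opens 5-exo-tet with inversion to set (2S) and form the dihydrofuran C–O bond, while the hydroperoxide alone is too weak an electrophile to hydroxylate the enolised ring; the closest known chemistry is hafnium or zirconium bis-hydroxamic acid asymmetric epoxidation of homoallylic and bishomoallylic alcohols and VO(acac)2/t-BuOOH epoxidation–cyclisation of bishomoallylic alcohols to 2-(2-hydroxypropan-2-yl)tetrahydrofurans.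

**Step 5**
Reactants: 11 bicyclic allyl prenyl dihydrofuran; 12 potassium peroxymonosulfate (as Oxone)
Product: 13 (2S,3aR)-7-{[(2R)-3,3-dimethyloxiran-2-yl]methyl}-4-hydroxy-2-(2-hydroxypropan-2-yl)-5-(2-methylpropanoyl)-3a-(prop-2-en-1-yl)-3,3a-dihydro-1-benzofuran-6(2H)-one
Conditions: D-fructose-derived Shi ketone (30 mol %), Oxone (2KHSO5·KHSO4·K2SO4, 1.4 equiv KHSO5), K2CO3, Bu4NHSO4, MeCN–DMM / aq Na2B4O7–Na2EDTA (pH 10.5), 0 °C, 2 h; work-up at pH 5–6
Reagents that add atoms: potassium peroxymonosulfate (12), [K+].[O-]S(=O)(=O)OO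
Why: Shi asymmetric epoxidation, in which the chiral dioxirane reacts with the trisubstituted prenyl alkene far faster than with the monosubstituted allyl group or the push–pull enol ether, the spiro transition state of the D-fructose-derived ketone gives the (R)-epoxide, and the epoxide is left alone because its neighbours are now an ether oxygen and a chelated, weakly nucleophilic triketone oxygen.

**Step 6**
Reactants: 13 allyl epoxide; 14 2-methylbut-2-ene
Product: 15 (2S,3aR)-7-{[(2R)-3,3-dimethyloxiran-2-yl]methyl}-4-hydroxy-2-(2-hydroxypropan-2-yl)-3a-(3-methylbut-2-en-1-yl)-5-(2-methylpropanoyl)-3,3a-dihydro-1-benzofuran-6(2H)-one (CNP0395488.1)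
Conditions: second-generation Grubbs catalyst RuCl2(=CHPh)(H2IMes)(PCy3) (5 mol %), 2-methylbut-2-ene (30 equiv), CH2Cl2, 40 °C
Reagents that add atoms: 2-methylbut-2-ene (14), CC=C(C)C
Why: olefin cross-metathesis of the terminal allyl group with the trisubstituted partner installs the isopropylidene terminus (allyl to prenyl) with loss of propene, and the epoxide, tertiary alcohol, enol and all three stereocentres are untouched.

**Compound list**
1 | phloroglucinol (benzene-1,3,5-triol) | Oc1cc(O)cc(O)c1 | starting material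
2 | isobutyryl chloride (2-methylpropanoyl chloride) | CC(C)C(Cl)=O | starting material
3 | phlorisobutyrophenone, 2-methyl-1-(2,4,6-trihydroxyphenyl)propan-1-one | CC(C)C(=O)c1c(O)cc(O)cc1O | intermediate
4 | prenyl bromide (1-bromo-3-methylbut-2-ene) | CC(C)=CCBr | starting material
5 | monoprenyl phlorisobutyrophenone, 2-methyl-1-[2,4,6-trihydroxy-3-(3-methylbut-2-en-1-yl)phenyl]propan-1-one, formed in the flask | CC(C)C(=O)c1c(O)cc(O)c(CC=C(C)C)c1O | intermediate
6 | deoxycohumulone, 2-methyl-1-[2,4,6-trihydroxy-3,5-bis(3-methylbut-2-en-1-yl)phenyl]propan-1-one | CC(C)C(=O)c1c(O)c(CC=C(C)C)c(O)c(CC=C(C)C)c1O | intermediate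
7 | allyl methyl carbonate | C=CCOC(=O)OC | starting material
8 | (6S)-3,5-dihydroxy-4,6-bis(3-methylbut-2-en-1-yl)-2-(2-methylpropanoyl)-6-(prop-2-en-1-yl)cyclohexa-2,4-dien-1-one | C=CC[C@]1(CC=C(C)C)C(O)=C(CC=C(C)C)C(O)=C(C(=O)C(C)C)C1=O | intermediate
9 | cumene hydroperoxide | CC(C)(OO)c1ccccc1 | starting material
10 | (6S)-6-{[(2R)-3,3-dimethyloxiran-2-yl]methyl}-3,5-dihydroxy-4-(3-methylbut-2-en-1-yl)-2-(2-methylpropanoyl)-6-(prop-2-en-1-yl)cyclohexa-2,4-dien-1-one, formed in the flask | C=CC[C@]1(C[C@H]2OC2(C)C)C(O)=C(CC=C(C)C)C(O)=C(C(=O)C(C)C)C1=O | intermediate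
11 | (2S,3aR)-4-hydroxy-2-(2-hydroxypropan-2-yl)-7-(3-methylbut-2-en-1-yl)-5-(2-methylpropanoyl)-3a-(prop-2-en-1-yl)-3,3a-dihydro-1-benzofuran-6(2H)-one | C=CC[C@]12C[C@@H](C(C)(C)O)OC1=C(CC=C(C)C)C(=O)C(C(=O)C(C)C)=C2O | intermediate
12 | potassium peroxymonosulfate, KHSO5, the active component of Oxone | [K+].[O-]S(=O)(=O)OO | starting material
13 | (2S,3aR)-7-{[(2R)-3,3-dimethyloxiran-2-yl]methyl}-4-hydroxy-2-(2-hydroxypropan-2-yl)-5-(2-methylpropanoyl)-3a-(prop-2-en-1-yl)-3,3a-dihydro-1-benzofuran-6(2H)-one | C=CC[C@]12C[C@@H](C(C)(C)O)OC1=C(C[C@H]1OC1(C)C)C(=O)C(C(=O)C(C)C)=C2O | intermediate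
14 | 2-methylbut-2-ene | CC=C(C)C | starting material
15 | (2S,3aR)-7-{[(2R)-3,3-dimethyloxiran-2-yl]methyl}-4-hydroxy-2-(2-hydroxypropan-2-yl)-3a-(3-methylbut-2-en-1-yl)-5-(2-methylpropanoyl)-3,3a-dihydro-1-benzofuran-6(2H)-one | CC(C)=CC[C@]12C[C@@H](C(C)(C)O)OC1=C(C[C@H]1OC1(C)C)C(=O)C(C(=O)C(C)C)=C2O | target

**Step count and risks**
Total step count: 6. Longest linear sequence: 6.

The three steps most likely to fail are step 4, step 3 and step 5.

Step 4, the proposed new reaction, is the most exposed. Tetravalent hafnium may be held by the acyl β-diketone chelate instead of the C5 enol oxygen. Oxygen may be delivered to the C4 prenyl group, which would then cyclise the wrong way. The epoxide may also open 6-endo at the tertiary carbon. The fallback uses known chemistry and sets out from 8. Shi epoxidation with the D-fructose-derived ketone and 2.5 equiv KHSO5 converts both prenyl groups, and spares the allyl group, to give the bis-epoxide (6S)-4,6-bis{[(2R)-3,3-dimethyloxiran-2-yl]methyl}-3,5-dihydroxy-2-(2-methylpropanoyl)-6-(prop-2-en-1-yl)cyclohexa-2,4-dien-1-one F3. PPTS in CH2Cl2 then lets the free C5 enol oxygen open the C6 side-chain epoxide 5-exo with inversion. The C4 side-chain epoxide is left between the new ether oxygen and the chelated enol. The isomer from closure onto the C4 side chain must be removed by chromatography, so the yield is expected to be lower. This fallback comes back to the route at 13, and step 5 is then not needed.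

Step 3 may give low enantiomeric excess, O-allylation or a second allylation at C4. The fallback sets out from 6 and gives up enantiocontrol in the C–C step. Pd(PPh3)4 with allyl methyl carbonate gives racemic 3,5-dihydroxy-4,6-bis(3-methylbut-2-en-1-yl)-2-(2-methylpropanoyl)-6-(prop-2-en-1-yl)cyclohexa-2,4-dien-1-one F1. Step 4 is then run unchanged. Its catalyst fixes the (R)-epoxide, and hence (2S), on both enantiomers, so 11 forms together with its epimer (2S,3aS)-4-hydroxy-2-(2-hydroxypropan-2-yl)-7-(3-methylbut-2-en-1-yl)-5-(2-methylpropanoyl)-3a-(prop-2-en-1-yl)-3,3a-dihydro-1-benzofuran-6(2H)-one F2. The two are diastereomers and are separated on silica. The fallback comes back to the route at 11.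

Step 5 runs at pH 10.5 on a substrate that is then a triketonate anion. The anion may be hydroxylated at the acyl-bearing carbon, or its oxygen may open the new epoxide. The fallback sets out from 11 and gives up catalyst control in favour of neutral, anhydrous conditions. Dimethyldioxirane in acetone at −20 °C gives 13 together with its epoxide epimer (2S,3aR)-7-{[(2S)-3,3-dimethyloxiran-2-yl]methyl}-4-hydroxy-2-(2-hydroxypropan-2-yl)-5-(2-methylpropanoyl)-3a-(prop-2-en-1-yl)-3,3a-dihydro-1-benzofuran-6(2H)-one F4. The epimers are separated by preparative HPLC, with at most half the material carried on. The fallback comes back to the route at 13.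

**Further compounds**
F1 | step 3 | racemic 3,5-dihydroxy-4,6-bis(3-methylbut-2-en-1-yl)-2-(2-methylpropanoyl)-6-(prop-2-en-1-yl)cyclohexa-2,4-dien-1-one | C=CCC1(CC=C(C)C)C(O)=C(CC=C(C)C)C(O)=C(C(=O)C(C)C)C1=O
F2 | step 3 | (2S,3aS)-4-hydroxy-2-(2-hydroxypropan-2-yl)-7-(3-methylbut-2-en-1-yl)-5-(2-methylpropanoyl)-3a-(prop-2-en-1-yl)-3,3a-dihydro-1-benzofuran-6(2H)-one | C=CC[C@@]12C[C@@H](C(C)(C)O)OC1=C(CC=C(C)C)C(=O)C(C(=O)C(C)C)=C2O
F3 | step 4 | (6S)-4,6-bis{[(2R)-3,3-dimethyloxiran-2-yl]methyl}-3,5-dihydroxy-2-(2-methylpropanoyl)-6-(prop-2-en-1-yl)cyclohexa-2,4-dien-1-one | C=CC[C@]1(C[C@H]2OC2(C)C)C(O)=C(C[C@H]2OC2(C)C)C(O)=C(C(=O)C(C)C)C1=O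
F4 | step 5 | (2S,3aR)-7-{[(2S)-3,3-dimethyloxiran-2-yl]methyl}-4-hydroxy-2-(2-hydroxypropan-2-yl)-5-(2-methylpropanoyl)-3a-(prop-2-en-1-yl)-3,3a-dihydro-1-benzofuran-6(2H)-one | C=CC[C@]12C[C@@H](C(C)(C)O)OC1=C(C[C@@H]1OC1(C)C)C(=O)C(C(=O)C(C)C)=C2O
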